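The cyclohexenone ring (C1 ketone, C2 bearing the C7 hydroxymethyl, C3, C4, C5, C6) is opened at the C5–C6 bond. The feature exploited is the vicinal trans pair C6–O/C5–isopropyl, the signature of a carbonyl-ene closure: in one operation a confined chiral Brønsted acid turns an achiral (2E)-3-(silyloxymethyl)-7-methylocta-2,6-dienal, whose formyl group is cis to the homoprenyl chain, into the six-membered ring with both stereocentres and the C6 hydroxyl in place. The primary oxygen is carried as a triisopropylsilyl ether, more robust to the strong acid than the smaller silyl ethers. Oxygen is then walked onto C1 and C4 by a singlet-oxygen ene reaction and vinylogous Rubottom oxidation.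

Key step: step 5

Remark: ring atoms keep the target numbering in all ring intermediates (C1 carbonyl carbon, C2 bearing exocyclic C7, C3, C4, C5 isopropyl, C6 acyloxy).
Remark: the sense of induction of the chiral acid in step 5 is assigned by analogy with the parent terpene aldehyde; both catalyst antipodes derive from commercial BINOL, and the one that gives the (1S,6R) alcohol is used.

Step 1
Reactants: 1 but-2-yne-1,4-diol
Product: 2 4-[(triisopropylsilyl)oxy]but-2-yn-1-ol
Conditions: NaH (1.0 equiv), THF, 0 °C to rt; TIPSCl (1.0 equiv)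
Reagents that add atoms: chlorotriisopropylsilane (TIPSCl), CC(C)[Si](Cl)(C(C)C)C(C)C
Why: O-silylation of a symmetrical diol through its sparingly soluble monosodium alkoxide should stop after one silyl group, and unreacted diol is removed with water.

Step 2
Reactants: 2 4-[(triisopropylsilyl)oxy]but-2-yn-1-ol
Product: 4 (2Z)-3-iodo-4-[(triisopropylsilyl)oxy]but-2-en-1-ol, via cyclic alkenylalanate 3 (not isolated)
Conditions: NaAlH2(OCH2CH2OMe)2, THF, 0 °C; EtOAc; I2, −78 to 0 °C; aq. potassium sodium tartrate
Reagents that add atoms: iodine (I2), II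
Why: Hydroxyl-directed trans-hydroalumination of the propargylic alcohol places aluminium on C3 in a five-membered alkoxyalanate, and iodinolysis of the C–Al bond with retention gives the (Z)-3-iodo allylic alcohol; the mixture is kept at or below 0 °C so that the alanate does not expel the silyloxy group to give an allene.

Step 3
Reactants: 4 (2Z)-3-iodo-4-[(triisopropylsilyl)oxy]but-2-en-1-ol; 5 5-bromo-2-methylpent-2-ene
Product: 7 (2E)-7-methyl-3-{[(triisopropylsilyl)oxy]methyl}octa-2,6-dien-1-ol, via homoprenylzinc bromide 6 (not isolated)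
Conditions: 5, Zn dust (I2-activated), LiCl, THF, 50 °C; then 4, PdCl2(dppf) (5 mol %; dppf = 1,1'-bis(diphenylphosphino)ferrocene), THF, rt to 45 °C; 6 in excess (2.5 equiv)
Reagents that add atoms: none
Why: Negishi sp3–sp2 cross-coupling (zinc insertion, then zerovalent-palladium catalysis) proceeds with retention of the alkene geometry, and the free hydroxyl is tolerated as its zinc alkoxide when the organozinc is used in excess.

Step 4
Reactants: 7 (2E)-7-methyl-3-{[(triisopropylsilyl)oxy]methyl}octa-2,6-dien-1-ol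
Product: 8 (2E)-7-methyl-3-{[(triisopropylsilyl)oxy]methyl}octa-2,6-dienal
Conditions: MnO2 (activated, excess), CH2Cl2, rt
Reagents that add atoms: none
Why: Chemoselective MnO2 oxidation of the primary allylic alcohol under neutral conditions should keep the (2E) geometry (formyl cis to the homoprenyl chain) and the silyl ether.

Step 5
Reactants: 8 (2E)-7-methyl-3-{[(triisopropylsilyl)oxy]methyl}octa-2,6-dienal
Product: 9 (1S,6R)-6-(prop-1-en-2-yl)-3-{[(triisopropylsilyl)oxy]methyl}cyclohex-2-en-1-ol (trans)
Conditions: IDPi acid HN[P(=NSO2CF3)(O2Ar*)]2 (2 mol %; Ar*O2 = 3,3'-bis[3,5-bis(trifluoromethyl)phenyl]-1,1'-binaphthalene-2,2'-diolate, antipode as in the remark), CH2Cl2, 4 Å molecular sieves, −40 °C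
Reagents that add atoms: none
Why: The acid activates the enal carbonyl inside its chiral pocket, the trisubstituted alkene adds through its inner carbon (future C5) to the formyl carbon (future C6) and a methyl hydrogen passes to oxygen (concerted asynchronous carbonyl-ene, or Prins addition followed by proton loss from the tertiary cation within the ion pair), which gives the isopropenyl group and the secondary alcohol. The closest known reaction is the catalytic asymmetric carbonyl-ene cyclisation of neral to trans-isopiperitenol with confined imidodiphosphorimidate acids, together with the cyclisation of citronellal to isopulegol. The ring closes in a 6-exo-trig mode at the carbonyl carbon (type 1 intramolecular ene, the tether joining the enophile to the olefinic terminus of the ene unit). C6 and C5 are set trans by a chair-like transition state with the forming C–O bond and the isopropenyl group both equatorial, and their absolute configuration by the chiral counter-anion, since the substrate is achiral. The step needs enantioface selectivity, trans selectivity and survival of the acid-labile allylic alcohol: the (2E) geometry holds the formyl group and the nucleophilic alkene on the same side, the confined pocket suppresses ionisation and bimolecular pathways, and the inductively withdrawing silyloxymethyl group makes the product allyl cation harder to form than in the parent terpene.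

Step 6
Reactants: 9 (1S,6R)-6-(prop-1-en-2-yl)-3-{[(triisopropylsilyl)oxy]methyl}cyclohex-2-en-1-ol
Product: 10 (1R,6R)-6-(propan-2-yl)-3-{[(triisopropylsilyl)oxy]methyl}cyclohex-2-en-1-ol
Conditions: H2 (1 atm), RhCl(PPh3)3 (5 mol %), toluene/EtOH, rt
Reagents that add atoms: none
Why: Homogeneous hydrogenation with RhCl(PPh3)3 reduces the unhindered 1,1-disubstituted isopropenyl alkene far faster than the trisubstituted ring alkene and does not cleave the allylic C–O bond; no stereocentre is touched (the descriptor of the carbinol carbon changes from S to R for priority reasons only).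

Step 7
Reactants: 11 [(tert-butyldimethylsilyl)oxy]acetaldehyde; 12 ethyl 2-(triphenylphosphoranylidene)propanoate
Product: 13 ethyl (2E)-4-[(tert-butyldimethylsilyl)oxy]-2-methylbut-2-enoate
Conditions: CH2Cl2, rt to 40 °C
Reagents that add atoms: none
Why: Wittig olefination with a stabilised α-methyl ylide should give the (E)-trisubstituted enoate, with the ester trans to the silyloxymethyl group.

Step 8
Reactants: 13 ethyl (2E)-4-[(tert-butyldimethylsilyl)oxy]-2-methylbut-2-enoate
Product: 14 (2E)-4-[(tert-butyldimethylsilyl)oxy]-2-methylbut-2-enoic acid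
Conditions: LiOH·H2O, THF/MeOH/H2O, 0 °C to rt; then cold aq. HCl to pH 4
Reagents that add atoms: lithium hydroxide (hydroxide supplies the new carboxyl oxygen), [Li+].[OH-]
Why: Saponification (acyl substitution by hydroxide) at or below room temperature should leave the primary silyl ether and the alkene geometry intact, and acidification is stopped at pH 4.

Step 9
Reactants: 10 (1R,6R)-6-(propan-2-yl)-3-{[(triisopropylsilyl)oxy]methyl}cyclohex-2-en-1-ol; 14 (2E)-4-[(tert-butyldimethylsilyl)oxy]-2-methylbut-2-enoic acid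
Product: 15 (1R,6R)-6-(propan-2-yl)-3-{[(triisopropylsilyl)oxy]methyl}cyclohex-2-en-1-yl (2E)-4-[(tert-butyldimethylsilyl)oxy]-2-methylbut-2-enoate
Conditions: DCC, 4-(dimethylamino)pyridine (DMAP, 0.1 equiv), CH2Cl2, 0 °C to rt
Reagents that add atoms: none
Why: Steglich esterification (carbodiimide activation, acyl transfer through the acylpyridinium) acylates the hindered secondary allylic alcohol with retention at C6, and the low temperature and catalytic amount of base should keep the enoate from deconjugating.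

Step 10
Reactants: 15 (1R,6R)-6-(propan-2-yl)-3-{[(triisopropylsilyl)oxy]methyl}cyclohex-2-en-1-yl (2E)-4-[(tert-butyldimethylsilyl)oxy]-2-methylbut-2-enoate
Product: 17 (1R,6R)-2-oxo-6-(propan-2-yl)-3-{[(triisopropylsilyl)oxy]methyl}cyclohex-3-en-1-yl (2E)-4-[(tert-butyldimethylsilyl)oxy]-2-methylbut-2-enoate, via allylic hydroperoxide 16 (not isolated)
Conditions: O2, 5,10,15,20-tetraphenylporphyrin (cat.), visible light, CH2Cl2, 0 °C; then Ac2O, pyridine, DMAP (cat.), 0 °C to rt
Reagents that add atoms: dioxygen (as singlet oxygen), O=O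
Why: Schenck ene reaction of singlet oxygen at the trisubstituted ring alkene (O to C1, allylic H from C3, alkene to C2=C3; the hydrogens on C6 and C7 sit on oxygen-bearing carbons and are abstracted reluctantly, and the enoate is inert) followed by Kornblum–DeLaMare-type acetylative dehydration of the secondary hydroperoxide gives the enone, so the C1 configuration of the hydroperoxide is irrelevant.

Step 11
Reactants: 17 (1R,6R)-2-oxo-6-(propan-2-yl)-3-{[(triisopropylsilyl)oxy]methyl}cyclohex-3-en-1-yl (2E)-4-[(tert-butyldimethylsilyl)oxy]-2-methylbut-2-enoate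
Product: 18 (1R,6S)-6-(propan-2-yl)-3-{[(triisopropylsilyl)oxy]methyl}-2-[(trimethylsilyl)oxy]cyclohexa-2,4-dien-1-yl (2E)-4-[(tert-butyldimethylsilyl)oxy]-2-methylbut-2-enoate
Conditions: TMSOTf, Et3N, CH2Cl2, −20 to 0 °C; non-aqueous work-up (pentane, filtration), used crude
Reagents that add atoms: trimethylsilyl trifluoromethanesulfonate (TMSOTf), C[Si](C)(C)OS(=O)(=O)C(F)(F)F
Why: Soft enolisation (silyl triflate and tertiary amine) should give the linearly conjugated dienol ether by loss of a C4 proton, because enolisation towards C6 would create a fully substituted 1,2-dioxygenated alkene with three contiguous in-plane substituents next to the isopropyl-bearing carbon, and the ester carbonyls are not silylated at this temperature.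

Step 12
Reactants: 18 (1R,6S)-6-(propan-2-yl)-3-{[(triisopropylsilyl)oxy]methyl}-2-[(trimethylsilyl)oxy]cyclohexa-2,4-dien-1-yl (2E)-4-[(tert-butyldimethylsilyl)oxy]-2-methylbut-2-enoate
Product: 20 (1R,5R,6S)-5-hydroxy-2-oxo-6-(propan-2-yl)-3-{[(triisopropylsilyl)oxy]methyl}cyclohex-3-en-1-yl (2E)-4-[(tert-butyldimethylsilyl)oxy]-2-methylbut-2-enoate, via silyloxy vinyl epoxide 19 (not isolated)
Conditions: dimethyldioxirane (acetone solution), CH2Cl2, −78 to −30 °C; then 10 % aq. citric acid, THF, 0 °C
Reagents that add atoms: dimethyldioxirane, CC1(C)OO1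
Why: Vinylogous Rubottom oxidation: the electrophilic dioxirane epoxidises the terminal C3=C4 bond of the 1-silyloxy diene (C2 is fully substituted and shielded) on the face anti to the pseudo-axial isopropyl group on the neighbouring C5, and collapse of the epoxide followed by mild acid hydrolysis gives the 4-hydroxy enone with the C4 hydroxyl trans to isopropyl.

Step 13
Reactants: 20 (1R,5R,6S)-5-hydroxy-2-oxo-6-(propan-2-yl)-3-{[(triisopropylsilyl)oxy]methyl}cyclohex-3-en-1-yl (2E)-4-[(tert-butyldimethylsilyl)oxy]-2-methylbut-2-enoate; 21 propionic acid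
Product: 22 (1R,5S,6S)-2-oxo-5-(propanoyloxy)-6-(propan-2-yl)-3-{[(triisopropylsilyl)oxy]methyl}cyclohex-3-en-1-yl (2E)-4-[(tert-butyldimethylsilyl)oxy]-2-methylbut-2-enoate
Conditions: PPh3, diisopropyl azodicarboxylate (DIAD), toluene/THF, 0 °C to rt
Reagents that add atoms: none
Why: Mitsunobu esterification displaces the activated allylic C4 oxygen by propionate with inversion (SN2), turning the trans alcohol into the required cis propionate under neutral conditions that spare the base-sensitive acyloxy enone.

Step 14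
Reactants: 22 (1R,5S,6S)-2-oxo-5-(propanoyloxy)-6-(propan-2-yl)-3-{[(triisopropylsilyl)oxy]methyl}cyclohex-3-en-1-yl (2E)-4-[(tert-butyldimethylsilyl)oxy]-2-methylbut-2-enoate
Product: 23 (1R,5S,6S)-3-(hydroxymethyl)-2-oxo-5-(propanoyloxy)-6-(propan-2-yl)cyclohex-3-en-1-yl (2E)-4-hydroxy-2-methylbut-2-enoate
Conditions: HF·pyridine, pyridine, THF, 0 °C to rt
Reagents that add atoms: none
Why: Fluoride-mediated desilylation with buffered HF·pyridine cleaves both primary silyl ethers without base, so neither acyl migration nor elimination of the C4 ester towards a phenol should occur.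

Compound list
1 | but-2-yne-1,4-diol | OCC#CCO | starting material
2 | 4-[(triisopropylsilyl)oxy]but-2-yn-1-ol | OCC#CCO[Si](C(C)C)(C(C)C)C(C)C | intermediate
3 | cyclic sodium alkenylalanate (1,2-oxaluminole ring O–CH2–CH=C(CH2OTIPS)–Al, two 2-methoxyethoxy groups on aluminium) | [Na+].COCCO[Al-]1(OCCOC)OCC=C1CO[Si](C(C)C)(C(C)C)C(C)C | intermediate
4 | (2Z)-3-iodo-4-[(triisopropylsilyl)oxy]but-2-en-1-ol | OC/C=C(/CO[Si](C(C)C)(C(C)C)C(C)C)I | intermediate
5 | 5-bromo-2-methylpent-2-ene | CC(C)=CCCBr | starting material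
6 | (4-methylpent-3-en-1-yl)zinc bromide | CC(C)=CCC[Zn]Br | intermediate
7 | (2E)-7-methyl-3-{[(triisopropylsilyl)oxy]methyl}octa-2,6-dien-1-ol | OC/C=C(/CO[Si](C(C)C)(C(C)C)C(C)C)CCC=C(C)C | intermediate
8 | (2E)-7-methyl-3-{[(triisopropylsilyl)oxy]methyl}octa-2,6-dienal | O=C/C=C(/CO[Si](C(C)C)(C(C)C)C(C)C)CCC=C(C)C | intermediate
9 | (1S,6R)-6-(prop-1-en-2-yl)-3-{[(triisopropylsilyl)oxy]methyl}cyclohex-2-en-1-ol | C1CC(CO[Si](C(C)C)(C(C)C)C(C)C)=C[C@H](O)[C@H]1C(C)=C | intermediate
10 | (1R,6R)-6-(propan-2-yl)-3-{[(triisopropylsilyl)oxy]methyl}cyclohex-2-en-1-ol | C1CC(CO[Si](C(C)C)(C(C)C)C(C)C)=C[C@H](O)[C@H]1C(C)C | intermediate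
11 | [(tert-butyldimethylsilyl)oxy]acetaldehyde | O=CCO[Si](C)(C)C(C)(C)C | starting material
12 | ethyl 2-(triphenylphosphoranylidene)propanoate | CCOC(=O)C(C)=P(c1ccccc1)(c1ccccc1)c1ccccc1 | starting material
13 | ethyl (2E)-4-[(tert-butyldimethylsilyl)oxy]-2-methylbut-2-enoate | CCOC(=O)/C(C)=C/CO[Si](C)(C)C(C)(C)C | intermediate
14 | (2E)-4-[(tert-butyldimethylsilyl)oxy]-2-methylbut-2-enoic acid | OC(=O)/C(C)=C/CO[Si](C)(C)C(C)(C)C | intermediate
15 | (1R,6R)-6-(propan-2-yl)-3-{[(triisopropylsilyl)oxy]methyl}cyclohex-2-en-1-yl (2E)-4-[(tert-butyldimethylsilyl)oxy]-2-methylbut-2-enoate | C1CC(CO[Si](C(C)C)(C(C)C)C(C)C)=C[C@H](OC(=O)/C(C)=C/CO[Si](C)(C)C(C)(C)C)[C@H]1C(C)C | intermediate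
16 | (1R,6R)-2-hydroperoxy-6-(propan-2-yl)-3-{[(triisopropylsilyl)oxy]methyl}cyclohex-3-en-1-yl (2E)-4-[(tert-butyldimethylsilyl)oxy]-2-methylbut-2-enoate (hydroperoxide carbon not controlled) | C1C=C(CO[Si](C(C)C)(C(C)C)C(C)C)C(OO)[C@H](OC(=O)/C(C)=C/CO[Si](C)(C)C(C)(C)C)[C@H]1C(C)C | intermediate
17 | (1R,6R)-2-oxo-6-(propan-2-yl)-3-{[(triisopropylsilyl)oxy]methyl}cyclohex-3-en-1-yl (2E)-4-[(tert-butyldimethylsilyl)oxy]-2-methylbut-2-enoate | C1C=C(CO[Si](C(C)C)(C(C)C)C(C)C)C(=O)[C@H](OC(=O)/C(C)=C/CO[Si](C)(C)C(C)(C)C)[C@H]1C(C)C | intermediate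
18 | (1R,6S)-6-(propan-2-yl)-3-{[(triisopropylsilyl)oxy]methyl}-2-[(trimethylsilyl)oxy]cyclohexa-2,4-dien-1-yl (2E)-4-[(tert-butyldimethylsilyl)oxy]-2-methylbut-2-enoate | C1=CC(CO[Si](C(C)C)(C(C)C)C(C)C)=C(O[Si](C)(C)C)[C@H](OC(=O)/C(C)=C/CO[Si](C)(C)C(C)(C)C)[C@H]1C(C)C | intermediate
19 | 4,5-epoxide of 18 (oxirane across C3–C4 in target numbering, anti to the isopropyl group) | O1[C@@H]2[C@H]1C(CO[Si](C(C)C)(C(C)C)C(C)C)=C(O[Si](C)(C)C)[C@H](OC(=O)/C(C)=C/CO[Si](C)(C)C(C)(C)C)[C@H]2C(C)C | intermediate
20 | (1R,5R,6S)-5-hydroxy-2-oxo-6-(propan-2-yl)-3-{[(triisopropylsilyl)oxy]methyl}cyclohex-3-en-1-yl (2E)-4-[(tert-butyldimethylsilyl)oxy]-2-methylbut-2-enoate | O[C@@H]1C=C(CO[Si](C(C)C)(C(C)C)C(C)C)C(=O)[C@H](OC(=O)/C(C)=C/CO[Si](C)(C)C(C)(C)C)[C@H]1C(C)C | intermediate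
21 | propionic acid | CCC(=O)O | starting material
22 | (1R,5S,6S)-2-oxo-5-(propanoyloxy)-6-(propan-2-yl)-3-{[(triisopropylsilyl)oxy]methyl}cyclohex-3-en-1-yl (2E)-4-[(tert-butyldimethylsilyl)oxy]-2-methylbut-2-enoate | CCC(=O)O[C@H]1C=C(CO[Si](C(C)C)(C(C)C)C(C)C)C(=O)[C@H](OC(=O)/C(C)=C/CO[Si](C)(C)C(C)(C)C)[C@H]1C(C)C | intermediate
23 | (1R,5S,6S)-3-(hydroxymethyl)-2-oxo-5-(propanoyloxy)-6-(propan-2-yl)cyclohex-3-en-1-yl (2E)-4-hydroxy-2-methylbut-2-enoate | CCC(=O)O[C@H]1C=C(CO)C(=O)[C@H](OC(=O)/C(C)=C/CO)[C@H]1C(C)C | target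

Total step count: 14 (12 in the main line, 2 for the side-chain acid). Longest linear sequence: 12 steps (steps 1–6 and 9–14) from but-2-yne-1,4-diol.

Steps most likely to fail

Step 11. Enolisation may take the wrong direction: loss of the C6 proton instead of a C4 proton would give the cross-conjugated dienol ether, which step 12 would then oxidise at C6. The fallback avoids enolisation altogether and sets out from 15. Photooxygenation as in step 10 but with reductive work-up (PPh3) gives the C1 allylic alcohol F1. Treatment with 2,4-dinitrobenzenesulfenyl chloride and Et3N forms the sulfenate, which rearranges [2,3] to the C3 allylic sulfoxide F2. On warming, F2 undergoes syn-elimination with the only available β-hydrogen (on C4) to give the 1,3-diene F3, an overall 1,4-dehydration. Singlet-oxygen [4+2] cycloaddition on the face anti to the isopropyl group gives the endoperoxide F4. Kornblum–DeLaMare opening with Et3N removes the bridgehead hydrogen at C1 (the more acidic one, next to the acyloxy carbon) and returns to the route at 20.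

Step 5. The bulkier and less basic substrate may be poorly accommodated by the confined acid, leading to slow turnover, low enantioselectivity or acid-induced dehydration of the product. The fallback sets out from 8. Stoichiometric Me2AlCl (CH2Cl2, −78 °C) acts as Lewis acid and proton scavenger and holds the product as its aluminium alkoxide. It should give the racemic trans alcohol, that is 9 together with its mirror image, the (1R,6S) alcohol F5. Esterification of the racemate with (2S)-2-methoxy-2-phenylacetic acid (DCC, DMAP) gives two diastereomeric esters, the ester of 9 F6 and the ester of the mirror-image alcohol F7, which are separated by chromatography. Methanolysis of F6 (K2CO3, MeOH) comes back to the route at 9.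

Step 12. Facial selectivity may be poor or reversed: if the dienol ether reacts through its diequatorial conformer, the oxidant can enter syn to the isopropyl group. The fallback sets out from 18. The oxidation then delivers the C4-epimeric alcohol F8 (hydroxyl cis to isopropyl), which is not inverted but acylated with retention (propionic anhydride, pyridine, DMAP). This returns to the route at 22 without step 13; any 20 formed alongside is still taken through step 13, so both epimers converge.

Further compounds
F1 | step 11 | (1R,6R)-2-hydroxy-6-(propan-2-yl)-3-{[(triisopropylsilyl)oxy]methyl}cyclohex-3-en-1-yl (2E)-4-[(tert-butyldimethylsilyl)oxy]-2-methylbut-2-enoate (carbinol carbon not controlled) | C1C=C(CO[Si](C(C)C)(C(C)C)C(C)C)C(O)[C@H](OC(=O)/C(C)=C/CO[Si](C)(C)C(C)(C)C)[C@H]1C(C)C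
F2 | step 11 | (1R,6R)-4-[(2,4-dinitrophenyl)sulfinyl]-6-(propan-2-yl)-3-{[(triisopropylsilyl)oxy]methyl}cyclohex-2-en-1-yl (2E)-4-[(tert-butyldimethylsilyl)oxy]-2-methylbut-2-enoate (sulfur and its carbon not controlled) | C1C(S(=O)c2ccc(cc2[N+](=O)[O-])[N+](=O)[O-])C(CO[Si](C(C)C)(C(C)C)C(C)C)=C[C@H](OC(=O)/C(C)=C/CO[Si](C)(C)C(C)(C)C)[C@H]1C(C)C
F3 | step 11 | (1R,6S)-6-(propan-2-yl)-3-{[(triisopropylsilyl)oxy]methyl}cyclohexa-2,4-dien-1-yl (2E)-4-[(tert-butyldimethylsilyl)oxy]-2-methylbut-2-enoate | C1=CC(CO[Si](C(C)C)(C(C)C)C(C)C)=C[C@H](OC(=O)/C(C)=C/CO[Si](C)(C)C(C)(C)C)[C@H]1C(C)C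
F4 | step 11 | endoperoxide of F3 (2,3-dioxabicyclo[2.2.2]oct-5-ene, peroxide bridge across C1 and C4 anti to the isopropyl group) | O1O[C@@H]2C=C(CO[Si](C(C)C)(C(C)C)C(C)C)[C@H]1[C@H](OC(=O)/C(C)=C/CO[Si](C)(C)C(C)(C)C)[C@H]2C(C)C
F5 | step 5 | (1R,6S)-6-(prop-1-en-2-yl)-3-{[(triisopropylsilyl)oxy]methyl}cyclohex-2-en-1-ol | C1CC(CO[Si](C(C)C)(C(C)C)C(C)C)=C[C@@H](O)[C@@H]1C(C)=C
F6 | step 5 | (1S,6R)-6-(prop-1-en-2-yl)-3-{[(triisopropylsilyl)oxy]methyl}cyclohex-2-en-1-yl (2S)-2-methoxy-2-phenylacetate | C1CC(CO[Si](C(C)C)(C(C)C)C(C)C)=C[C@H](OC(=O)[C@@H](OC)c2ccccc2)[C@H]1C(C)=C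
F7 | step 5 | (1R,6S)-6-(prop-1-en-2-yl)-3-{[(triisopropylsilyl)oxy]methyl}cyclohex-2-en-1-yl (2S)-2-methoxy-2-phenylacetate | C1CC(CO[Si](C(C)C)(C(C)C)C(C)C)=C[C@@H](OC(=O)[C@@H](OC)c2ccccc2)[C@@H]1C(C)=C
F8 | step 12 | (1R,5S,6S)-5-hydroxy-2-oxo-6-(propan-2-yl)-3-{[(triisopropylsilyl)oxy]methyl}cyclohex-3-en-1-yl (2E)-4-[(tert-butyldimethylsilyl)oxy]-2-methylbut-2-enoate | O[C@H]1C=C(CO[Si](C(C)C)(C(C)C)C(C)C)C(=O)[C@H](OC(=O)/C(C)=C/CO[Si](C)(C)C(C)(C)C)[C@H]1C(C)C
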